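**Retrosynthetic overview**
- The target is a flavonol with free 3‑, 5‑, 3'‑ and 5'‑OH groups. The last step unmasks a 5‑O‑methyl, 3',5'‑di‑O‑benzyl precursor in one Lewis‑acid operation.
- Ring C, the only ring formed, comes from a 2'‑hydroxychalcone by Algar–Flynn–Oyamada oxidative cyclisation, which closes the O1–C2 bond and installs the 3‑OH.
- The chalcone comes from a Claisen–Schmidt condensation of the ring A acetophenone with the ring B aldehyde.
- The ring B aldehyde is obtained by O‑benzylation of 3,5‑dihydroxy‑4‑methoxybenzaldehyde; rings A and B are bought intact.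

Assumption: the target has no stereocentre, so the "single enantiomer" requirement needs no stereocontrol; the ring B aldehyde and the ring A acetophenone are both taken as catalogue compounds.

**Route**

Step 1
Reactants: 1 3,5-dihydroxy-4-methoxybenzaldehyde
Product: 2 3,5-bis(benzyloxy)-4-methoxybenzaldehyde
Conditions: BnBr (2.3 equiv), K2CO3 (3 equiv), DMF, 60 °C, 4 h
Reagents that add atoms: benzyl bromide, BrCc1ccccc1
Why: Williamson ether synthesis (SN2 O‑benzylation) of the two phenoxides formed by K2CO3; the aldehyde and the methyl ether are inert and no stereocentre is created.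

Step 2
Reactants: 2 3,5-bis(benzyloxy)-4-methoxybenzaldehyde; 3 1-(2-hydroxy-3,4,6-trimethoxyphenyl)ethan-1-one (2'-hydroxy-3',4',6'-trimethoxyacetophenone)
Product: 5 (E)-3-[3,5-bis(benzyloxy)-4-methoxyphenyl]-1-(2-hydroxy-3,4,6-trimethoxyphenyl)prop-2-en-1-one, via racemic aldol adduct 4 (not isolated)
Conditions: KOH (50% aq, 10 equiv), EtOH/THF, rt, 36 h; then 1 M HCl, 0 °C
Reagents that add atoms: none
Why: Claisen–Schmidt (crossed aldol) condensation of the methyl ketone enolate with the non‑enolisable aldehyde, followed by E1cB loss of water from 4, gives the conjugated, hydrogen‑bond‑stabilised E‑enone, so the stereocentre of 4 is destroyed; KOH is not consumed and water is the only co‑product.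

Step 3
Reactants: 5 (E)-3-[3,5-bis(benzyloxy)-4-methoxyphenyl]-1-(2-hydroxy-3,4,6-trimethoxyphenyl)prop-2-en-1-one
Product: 7 2-[3,5-bis(benzyloxy)-4-methoxyphenyl]-3-hydroxy-5,7,8-trimethoxy-4H-chromen-4-one, via racemic trans-dihydroflavonol 6 (not isolated)
Conditions: 30% aq H2O2 (6 equiv), 2 M aq NaOH (5 equiv), MeOH/THF, 0 °C → rt, 16 h; then 1 M HCl
Reagents that add atoms: hydrogen peroxide, OO
Why: Algar–Flynn–Oyamada oxidative cyclisation: conjugate addition of the 2'‑phenoxide with hydroxylation of the enolate by H2O2 gives 6, which a second equivalent of H2O2 dehydrogenates in base to the planar flavonol, so no stereocentre remains; benzyl and methyl ethers survive cold alkaline peroxide, NaOH is not consumed and H2O2 ends as water.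

Step 4
Reactants: 7 2-[3,5-bis(benzyloxy)-4-methoxyphenyl]-3-hydroxy-5,7,8-trimethoxy-4H-chromen-4-one
Product: 8 3,5-dihydroxy-2-(3,5-dihydroxy-4-methoxyphenyl)-7,8-dimethoxy-4H-chromen-4-one (target)
Conditions: BCl3 (1 M in CH2Cl2, 8 equiv), pentamethylbenzene (6 equiv), CH2Cl2, −78 °C, 1 h, then 0 °C, 2 h; then H2O
Reagents that add atoms: none
Why: Lewis‑acid ether cleavage: BCl3 removes both benzyl ethers at low temperature (the benzyl cation is trapped by pentamethylbenzene in a Friedel–Crafts alkylation) and on warming cleaves only the 5‑OMe, which is activated by boron chelation to the peri 4‑carbonyl; the non‑chelated 7‑, 8‑ and 4'‑methyl ethers stay, and no stereocentre is involved.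

**Compound list**

1 | 3,5-dihydroxy-4-methoxybenzaldehyde | COc1c(O)cc(C=O)cc1O | starting material
2 | 3,5-bis(benzyloxy)-4-methoxybenzaldehyde | COc1c(OCc2ccccc2)cc(C=O)cc1OCc1ccccc1 | intermediate
3 | 1-(2-hydroxy-3,4,6-trimethoxyphenyl)ethan-1-one | CC(=O)c1c(O)c(OC)c(OC)cc1OC | starting material
4 | (±)-3-[3,5-bis(benzyloxy)-4-methoxyphenyl]-3-hydroxy-1-(2-hydroxy-3,4,6-trimethoxyphenyl)propan-1-one (racemic, formed in the flask) | O=C(CC(O)c1cc(OCc2ccccc2)c(OC)c(OCc2ccccc2)c1)c1c(O)c(OC)c(OC)cc1OC | intermediate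
5 | (E)-3-[3,5-bis(benzyloxy)-4-methoxyphenyl]-1-(2-hydroxy-3,4,6-trimethoxyphenyl)prop-2-en-1-one | O=C(/C=C/c1cc(OCc2ccccc2)c(OC)c(OCc2ccccc2)c1)c1c(O)c(OC)c(OC)cc1OC | intermediate
6 | (±)-trans-2-[3,5-bis(benzyloxy)-4-methoxyphenyl]-3-hydroxy-5,7,8-trimethoxy-2,3-dihydro-4H-chromen-4-one (racemic, 2R,3R enantiomer drawn, formed in the flask) | COc1cc(OC)c2C(=O)[C@H](O)[C@@H](c3cc(OCc4ccccc4)c(OC)c(OCc4ccccc4)c3)Oc2c1OC | intermediate
7 | 2-[3,5-bis(benzyloxy)-4-methoxyphenyl]-3-hydroxy-5,7,8-trimethoxy-4H-chromen-4-one | COc1cc(OC)c2c(=O)c(O)c(-c3cc(OCc4ccccc4)c(OC)c(OCc4ccccc4)c3)oc2c1OC | intermediate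
8 | 3,5-dihydroxy-2-(3,5-dihydroxy-4-methoxyphenyl)-7,8-dimethoxy-4H-chromen-4-one (achiral) | COc1cc(O)c2c(=O)c(O)c(-c3cc(O)c(OC)c(O)c3)oc2c1OC | target

**Step count and risks**

Total step count: 4. Longest linear sequence: 4 steps (1 → 2 → 5 → 7 → 8); acetophenone 3 enters at step 2 without prior steps.

Steps most likely to fail:

Step 3 (Algar–Flynn–Oyamada). The 6'‑methoxy group of chalcone 5 favours competing α‑attack to an aurone, so the flavonol yield may be low. The fallback sets out from 5 and builds the pyranone first, then oxygenates C3 separately. Oxidative cyclisation with catalytic I2 in DMSO at 120 °C gives the flavone 2-[3,5-bis(benzyloxy)-4-methoxyphenyl]-5,7,8-trimethoxy-4H-chromen-4-one F1. C3 lithiation with LiN(iPr)2 in THF at −78 °C and trapping with B(OMe)3 gives the boronate dimethyl [2-(3,5-bis(benzyloxy)-4-methoxyphenyl)-5,7,8-trimethoxy-4-oxo-4H-chromen-3-yl]boronate F2, which is not isolated. Oxidation with H2O2/AcOH then delivers the flavonol, and the fallback comes back to the route at 7.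

Step 4 (global BCl3 unmasking). Over‑demethylation at the doubly ortho‑flanked 4'‑OMe or 8‑OMe, or incomplete 5‑O‑demethylation, could erode the yield. The fallback sets out from 7 and separates the two events into orthogonal operations. Chelation‑controlled demethylation with MgI2·OEt2 in THF/toluene at 70 °C, with the benzyl ethers still masking ring B, gives 2-[3,5-bis(benzyloxy)-4-methoxyphenyl]-3,5-dihydroxy-7,8-dimethoxy-4H-chromen-4-one F3. Neutral hydrogenolysis (H2, 1 atm, 10% Pd/C, EtOAc/MeOH, rt) then removes both benzyl groups, and the fallback comes back to the route at 8.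

Step 2 (Claisen–Schmidt). The phenoxide of 3 slows enolisation, and the 2'‑hydroxy‑6'‑methoxychalcone can partly close to the flavanone in base. The fallback sets out from 3 and masks the phenol before the condensation. NaH and MOMCl in DMF at 0 °C give 1-[3,4,6-trimethoxy-2-(methoxymethoxy)phenyl]ethan-1-one F4. Condensation with 2 (KOH, EtOH, rt) gives (E)-3-[3,5-bis(benzyloxy)-4-methoxyphenyl]-1-[3,4,6-trimethoxy-2-(methoxymethoxy)phenyl]prop-2-en-1-one F5. Brief treatment with 3 M HCl in MeOH at 50 °C removes the acetal, and the fallback comes back to the route at 5.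

**Further compounds**

F1 | step 3 | 2-[3,5-bis(benzyloxy)-4-methoxyphenyl]-5,7,8-trimethoxy-4H-chromen-4-one | COc1cc(OC)c2c(=O)cc(-c3cc(OCc4ccccc4)c(OC)c(OCc4ccccc4)c3)oc2c1OC
F2 | step 3 | dimethyl [2-(3,5-bis(benzyloxy)-4-methoxyphenyl)-5,7,8-trimethoxy-4-oxo-4H-chromen-3-yl]boronate | COB(OC)c1c(-c2cc(OCc3ccccc3)c(OC)c(OCc3ccccc3)c2)oc2c(OC)c(OC)cc(OC)c2c1=O
F3 | step 4 | 2-[3,5-bis(benzyloxy)-4-methoxyphenyl]-3,5-dihydroxy-7,8-dimethoxy-4H-chromen-4-one | COc1cc(O)c2c(=O)c(O)c(-c3cc(OCc4ccccc4)c(OC)c(OCc4ccccc4)c3)oc2c1OC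
F4 | step 2 | 1-[3,4,6-trimethoxy-2-(methoxymethoxy)phenyl]ethan-1-one | CC(=O)c1c(OCOC)c(OC)c(OC)cc1OC
F5 | step 2 | (E)-3-[3,5-bis(benzyloxy)-4-methoxyphenyl]-1-[3,4,6-trimethoxy-2-(methoxymethoxy)phenyl]prop-2-en-1-one | O=C(/C=C/c1cc(OCc2ccccc2)c(OC)c(OCc2ccccc2)c1)c1c(OCOC)c(OC)c(OC)cc1OC
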